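No exchange can spend more incoming ligand than the flask was charged with, and each exchange frees one leaving ligand, so both free ligands are estimated here from the charge by counting the exchanges held in the complexes.

| setting | spring | noon | midnight | south | north |
|---|---|---|---|---|---|
| starting complex | 0.10 M | 0.10 M | 0.10 M | 0.10 M | 0.10 M |
| incoming ligand | 0.43 equiv | 1.5 equiv | 2.9 equiv | 0.500 equiv | 4.00 equiv |
| remark | run made earlier | run made earlier | run made earlier |  |  |
| time |  |  |  | 15 h | 15 h |

| run | time / h | complex with one exchanged / % | complex with two exchanged / % | starting complex / % |
|---|---|---|---|---|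
| spring | 3.00 | 33 | 4 | 69 |
| spring | 6.00 | 32 | 3 | 62 |
| spring | 10.0 | 35 | 2 | 58 |
| spring | 12.0 | 33 | 0 | 59 |
| spring | 15.0 | 31 | 1 | 59 |
| noon | 1.33 | 51 | 7 | 30 |
| noon | 2.50 | 57 | 19 | 18 |
| noon | 4.00 | 50 | 25 | 14 |
| noon | 8.00 | 47 | 31 | 6 |
| noon | 15.0 | 33 | 31 | 6 |
| midnight | 1.33 | 54 | 30 | 7 |
| midnight | 4.00 | 24 | 41 | 1 |
| midnight | 8.00 | 12 | 45 | 3 |
| midnight | 10.0 | 11 | 47 | 0 |
| midnight | 15.0 | 4 | 48 | 2 |

(readings scatter by 2 percentage points)

* which of these holds the largest part of the starting complex at the end of south (complex with two exchanged / complex with one exchanged / complex with three exchanged / starting complex)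
* which of these holds the largest part of the starting complex at the end of north (complex with two exchanged / complex with one exchanged / complex with three exchanged / starting complex)
* complex with one exchanged at the end of north, in percent of the starting complex charged

In spring, starting complex stands 2 percentage points above what the charge of incoming ligand, the limiting reagent, leaves. The same offset puts south near 52.0% starting complex, more than the 48.0% for everything else together.

For north, midnight's last readings serve, taking what they miss as complex with three exchanged:

missing = 46.0%
leaving ligand = one-exchanged + 2 × two-exchanged + 3 × missing = 2.38 equivalents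
incoming ligand = 0.520 equivalents

The exchange quotient of a step is the more exchanged complex over the less exchanged, times leaving over incoming ligand. It stands still once the step has come to rest. Midnight reads 54.9 for one to two and 4.39 for two to three.

Complex with one exchanged fell early at midnight with an apparent life of 3.29 h, an average over two readings while incoming ligand was falling too, and shorter than the 15 h of north, so north is reckoned at rest. With x the share of two-exchanged, north holds 1 − x three-exchanged, 1 + x incoming and 3 − x leaving ligand in equivalents:

x = 31.7%, three-exchanged = 68.3%
one-exchanged = x × leaving / incoming / quotient = 1.18%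

The weak link is the single reading of 4%, with scatter 2 points. Read as 6.00%, it lowers the quotient to 36.6 and raises the answer to 1.77%.

The forecast gave starting complex for south, complex with three exchanged for north and 0.5% of complex with one exchanged, less than this reckoning, saying “three-exchanged should lead, though this is an inference”.

South ends with starting complex at 52.3%. North ends with complex with three exchanged at 60.0% and complex with one exchanged at 1.88%.

    starting complex + complex with two exchanged → side product (k = 7.25 × 10⁻⁴ L mol⁻¹ s⁻¹)
    complex with one exchanged + incoming ligand ⇌ leaving ligand + complex with two exchanged (K = 34.0, k = 8.64 × 10⁻⁴ L mol⁻¹ s⁻¹)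
    complex with two exchanged + incoming ligand ⇌ leaving ligand + complex with three exchanged (K = 3.00, k = 6.68 × 10⁻⁴ L mol⁻¹ s⁻¹)
    starting complex + incoming ligand ⇌ leaving ligand + complex with one exchanged (K = 41.0, k = 0.00248 L mol⁻¹ s⁻¹)

North's simulated amounts at 15.0 h are 35.3% two-exchanged, 0.255 M leaving ligand and 0.145 M incoming ligand. Through the quotient they give 1.13% one-exchanged, against 1.88% in the flask. The same flask read at 4.0 h has 38.1% two-exchanged, 0.235 M leaving ligand and 0.165 M incoming ligand, so the quotient gives 0.988%, while that reading holds ten times as much, 10.4%.

(All runs come from a simulation from invented constants, noise included.)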